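The target is cut at the C2–C3 bond of its propane-1,3-diyl tether, i.e. the bond between the benzylic carbon on the para-oxygenated benzene ring and the central CH2. Drawn as a C=C, that bond is the direct outcome of a ruthenium-carbene cross-metathesis between two terminal alkenes. In one operation the key step joins the vinyl group of phenol-acetylated 4-vinylphenol to the allyl group of allyl docosanoate with loss of ethylene, assembling the complete carbon and oxygen skeleton. The precursor pair is an aryl–CH=CH2 unit and a CH2=CH–CH2–O–acyl unit, each a plain monosubstituted alkene. Hydrogenation of the new alkene and chemoselective removal of the phenolic acetate finish the synthesis.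

Key step: step 2

Remark: the target has no stereocentre; the only stereochemical element on the way is the E alkene made in the key step, which the following hydrogenation removes.

Step 1
Reactants: 1 docosanoyl chloride; 2 allyl alcohol (1.2 equiv)
Product: 3 allyl docosanoate
Conditions: pyridine (1.5 equiv), CH2Cl2, 0 °C to rt
Reagents that add atoms: none
Why: Nucleophilic acyl substitution (O-acylation of a primary alcohol by an acyl chloride), with pyridine as acyl-transfer catalyst and HCl acceptor; the terminal alkene is a spectator.

Step 2
Reactants: 3 allyl docosanoate; 4 4-acetoxystyrene (4-ethenylphenyl acetate)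
Product: 5 (E)-3-[4-(acetyloxy)phenyl]prop-2-en-1-yl docosanoate
Conditions: RuCl2(H2IMes)(=CH-C6H4-2-OiPr) (second-generation Hoveyda–Grubbs catalyst, H2IMes = 1,3-dimesitylimidazolidin-2-ylidene, 3 mol %), 4 (3 equiv), 1,4-benzoquinone (10 mol %), CH2Cl2, 40 °C, argon sparge
Reagents that add atoms: none
Why: Olefin cross-metathesis through ruthenacyclobutanes: the ruthenium alkylidene adds each terminal C=C in a [2+2] manner and the four-membered ring cycloreverts, so the two =CH2 ends leave as ethylene while the ArCH= and =CH–CH2–O fragments are joined at the benzylic carbon. The closest known reaction type is the ruthenium-carbene cross-metathesis of styrenes with allylic esters. No ring is closed and no stereocentre is created; the alkene should form as the conjugated E isomer under thermodynamic control, and its geometry is irrelevant because step 3 saturates it. The selectivity needed is cross- over self-metathesis, secured by the excess of the inexpensive styrene 4, by continuous removal of ethylene, and by the fact that any self-metathesis dimer of 3 remains a reactive internal alkene that is drawn back into the cycle and converted to 5. Neither partner carries a second alkene or a strongly coordinating group, the aryl acetate and the alkyl ester are inert to the catalyst, and 1,4-benzoquinone should suppress ruthenium hydride-induced migration of the allylic double bond.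

Step 3
Reactants: 5 (E)-3-[4-(acetyloxy)phenyl]prop-2-en-1-yl docosanoate
Product: 6 3-[4-(acetyloxy)phenyl]propyl docosanoate
Conditions: H2 (3 atm), RhCl(PPh3)3 (5 mol %), toluene/EtOH 1:1, rt to 40 °C
Reagents that add atoms: none
Why: Homogeneous hydrogenation with RhCl(PPh3)3, a monovalent rhodium complex, adds H2 syn to the unhindered 1,2-disubstituted alkene through oxidative addition, alkene insertion and reductive elimination without forming allyl-metal species, so the allylic C–O bond, the arene and both esters should survive, which palladium on carbon would not guarantee; the acetate stays on the phenol at this stage because a free para-hydroxycinnamyl ester could ionise through a quinone methide.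

Step 4
Reactants: 6 3-[4-(acetyloxy)phenyl]propyl docosanoate
Product: 7 3-(4-hydroxyphenyl)propyl docosanoate
Conditions: pyrrolidine (3 equiv), THF, 0 °C to rt; dilute aqueous citric acid work-up
Reagents that add atoms: none
Why: Chemoselective aminolysis of an aryl ester: the phenoxide is a much better leaving group than an alkoxide, so the secondary amine should take the acetyl group from the phenol at or below room temperature and leave the primary alkyl docosanoate untouched, while THF keeps the waxy substrate in solution.

Compound list
1 | docosanoyl chloride | CCCCCCCCCCCCCCCCCCCCCC(=O)Cl | starting material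
2 | allyl alcohol (prop-2-en-1-ol) | OCC=C | starting material
3 | allyl docosanoate (prop-2-en-1-yl docosanoate) | CCCCCCCCCCCCCCCCCCCCCC(=O)OCC=C | intermediate
4 | 4-acetoxystyrene (4-ethenylphenyl acetate) | CC(=O)Oc1ccc(C=C)cc1 | starting material
5 | (E)-3-[4-(acetyloxy)phenyl]prop-2-en-1-yl docosanoate | CCCCCCCCCCCCCCCCCCCCCC(=O)OC/C=C/c1ccc(OC(C)=O)cc1 | intermediate
6 | 3-[4-(acetyloxy)phenyl]propyl docosanoate | CCCCCCCCCCCCCCCCCCCCCC(=O)OCCCc1ccc(OC(C)=O)cc1 | intermediate
7 | 3-(4-hydroxyphenyl)propyl docosanoate | CCCCCCCCCCCCCCCCCCCCCC(=O)OCCCc1ccc(O)cc1 | target

Total step count: 4
Longest linear sequence: 4 steps (1 → 3 → 5 → 6 → 7; compound 4 is purchased)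

Steps most likely to fail

First, step 2 (cross-metathesis). Self-metathesis of either alkene may outpace the cross-coupling, the catalyst may decay through its methylidene form before 3 is consumed, or the allyl double bond may migrate toward the ester oxygen. The fallback changes the bond construction and makes the aryl–CH2 bond instead. Setting out from 3, anti-Markovnikov hydroboration with 9-borabicyclo[3.3.1]nonane (THF, 0 °C to rt) should give 3-(9-borabicyclo[3.3.1]nonan-9-yl)propyl docosanoate F1. This is coupled in the same flask with purchased 4-bromophenyl acetate (CC(=O)Oc1ccc(Br)cc1) in a B-alkyl Suzuki–Miyaura reaction (PdCl2(dppf), anhydrous K3PO4, THF/DMF, 50 °C). The detour comes back to the route at 6 and bypasses both 5 and step 3. Partial loss of the aryl acetate under the basic coupling would be harmless, since step 4 removes that group anyway.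

Second, step 3 (hydrogenation). The allylic C–O bond may be ionised or hydrogenolysed, hydrogen uptake by the conjugated disubstituted alkene may be slow, or ruthenium residues carried over may inhibit the catalyst. The fallback is a metal-free reduction. Setting out from 5, diimide generated in the flask from dipotassium azodicarboxylate (KO2C–N=N–CO2K) and acetic acid in CH2Cl2/MeOH at rt should transfer H2 in a concerted syn fashion. It cannot cleave C–O bonds, and the weakly acidic medium leaves the aryl acetate in place. The detour comes back at 6 and makes no new compound (F0).

Third, step 4 (acetate removal). Discrimination between the two esters may be incomplete, with amine attack on the docosanoate on prolonged exposure, or acetyl transfer from a poorly soluble substrate may be sluggish. The fallback changes the phenol protecting group to an acid-labile aryl tert-butyl ether, which is orthogonal to the alkyl ester. Setting out from 3, cross-metathesis with purchased 4-tert-butoxystyrene (CC(C)(C)Oc1ccc(C=C)cc1) under the conditions of step 2 should give (E)-3-(4-tert-butoxyphenyl)prop-2-en-1-yl docosanoate F2. Hydrogenation as in step 3 should give 3-(4-tert-butoxyphenyl)propyl docosanoate F3. CF3CO2H in CH2Cl2 at 0 °C should then release the phenol with loss of 2-methylpropene, rejoining the route at 7.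

Further compounds
F1 | step 2 | 3-(9-borabicyclo[3.3.1]nonan-9-yl)propyl docosanoate | CCCCCCCCCCCCCCCCCCCCCC(=O)OCCCB1C2CCCC1CCC2
F0 | step 3 | none | none
F2 | step 4 | (E)-3-(4-tert-butoxyphenyl)prop-2-en-1-yl docosanoate | CCCCCCCCCCCCCCCCCCCCCC(=O)OC/C=C/c1ccc(OC(C)(C)C)cc1
F3 | step 4 | 3-(4-tert-butoxyphenyl)propyl docosanoate | CCCCCCCCCCCCCCCCCCCCCC(=O)OCCCc1ccc(OC(C)(C)C)cc1
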